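L is the product wanted, and I ask which set-up holds more of it, the closed flask or the tank.

| flask | Q | remark | time |
|---|---|---|---|
| north-west | 0.20 M | run made earlier |  |
| west | 0.13 M | run made earlier |  |
| south-east | 0.30 M | run made earlier |  |
| alpha | 0.20 M | a closed flask charged with all of it at once and left for 6.0 h | 6.0 h |
| gamma | 0.20 M | a single well-mixed tank run continuously and read at steady state, 6.0 h in it on average |  |

- north-west (time / h: L / %, Q / %): 0.667: 31, 45; 1.33: 39, 29; 2.00: 39, 23; 2.50: 38, 19; 3.00: 39, 17; 4.00: 34, 15
- west (time / h: L / %, Q / %): 0.500: 24, 53; 1.33: 41, 28; 2.50: 40, 20; 4.00: 34, 16; 6.00: 30, 15; 8.00: 32, 14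
- south-east (time / h: L / %, Q / %): 0.500: 26, 55; 1.00: 36, 30; 1.50: 42, 24; 2.50: 40, 18; 4.00: 34, 16; 8.00: 29, 15

(scatter of a reading: 1.5 percentage points)

- a species is counted by the Q in it: one J counts as two
- the stated concentrations are those of everything mixed, before any reaction; amounts are the same in each set-up
- reactions considered so far: Q <-> L; Q <-> D; Q <-> E; 2 Q -> J
- the earlier runs were made in a closed, stirred flask

1. the set-up with the highest amount of L at the outlet or at the end, in percent of the Q put in ("none" if the first two lie within 2 percentage points) (alpha / gamma / none)
2. amount of L at the outlet or at the end, in percent of the Q put in, alpha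
3. amount of L at the outlet or at the end, in percent of the Q put in, gamma

In the north-west run, Q falls from the whole charge to 45% in 0.667 h, and the last west reading of Q is 14%. Taking that reading as the plateau, I estimate that the excess of Q over it falls by a factor e in 0.654 h, a relaxation time. My turnover count, the time held divided by this relaxation time, 9.18, is the same for alpha and, on average, for gamma.

At steady state, a first-order change in a well-mixed tank stays undone by a share of one over one plus the count, here 9.82% of that change. Taken on the highest south-east reading of L, 42%, that share is 4.12% of the charge, my estimate of what young liquid costs gamma. I expect gamma's liquid of middle age to repay this, so I commit to a tie.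

The forecast also says none, with 31% for alpha and 32% for gamma, holding that “the tank's output equals the batch curve averaged”.

The flask gives 32.2% in alpha and 31.9% in gamma, so the answer is none, with a gap of 0.30 percentage points, less than the margin. Changing the charge of Q from the west run's to alpha's leaves L at the west run's last reading time at 29.9%, against 30.5% before.

    Q ⇌ L (K = 1.80, k = 2.20 × 10⁻⁴ s⁻¹)
    Q ⇌ D (K = 2.50, k = 1.21 × 10⁻⁴ s⁻¹)
    Q ⇌ E (K = 2.98, k = 2.00 × 10⁻⁵ s⁻¹)
    2 Q → J (k = 6.21 × 10⁻⁵ M⁻¹ s⁻¹)

Alpha's 9.18 turnovers stand beside 6.86 half-lives of the step from Q to L, forward rate alone, but 0.623 of the step from Q to E, forward rate alone, whose half-life, 9.6 h, is longer than the first, 0.88 h. Left for 60.0 h, alpha has 91.7 turnovers and 6.25 half-lives of the step to E, and L stands at 19.7%.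

The earlier runs and the new flask stem from a simulated flask with made-up constants; noise was put on by code.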